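**Plan**

1. Retrosynthetic cuts: the silylethyl ester and the acetate; then C12–C13, between a primary C12 pinacol boronate on the bicyclic ester and the α-lithiated carbamate of (S)-but-3-en-2-ol; then C11–C12 (CH2 insertion into a C11 boronate), C4–CH3, C8=CH2, and C9–C11 together with C10–CH3 (cuprate addition/enolate alkylation of a Δ9(10)-8-octalone); the octalone goes back to a tetralin-1-carboxylic acid (Birch reduction).
2. Forward order: 6-methoxy-1-tetralone supplies ring A intact and its anisole ring becomes ring B; the octalone is made, the cis ring fusion and the C9 branch are installed in one operation, then the methylidene, the C4 methyl, the boron homologation, the fragment union at C13, acetylation and ester release.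
3. Stereochemistry: C4 is set by Ir-catalysed asymmetric hydrogenation and relays to C5 (equilibration), C10 (cuprate anti to the C5–C4 bond) and C9 (equilibration next to the C8 ketone); C4 is then made quaternary by methylation anti to the C10 methyl; C13 comes from (S)-but-3-en-2-ol through a stereospecific 1,2-metallate shift.
4. Enabling feature: C13 is a fully substituted allylic carbinol carbon (vinyl, CH3, O) bonded to the unbranched C12 methylene of the two-carbon tether to C9 of the cis-decalin, so C13 can be delivered as a configurationally defined α-oxyallyl carbenoid and C12 as a primary boronate.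

Key step: step 11

Remark 1: the SMILES defines a cis-fused decalin (H-5, the C10 methyl, the C4 carboxyl and the C9 side chain all on one face), i.e. (4S,5S,9S,10R,13R), a 5β-labdane; the route is built for this isomer.
Remark 2: positions are cited in labdane numbering (C4 carboxyl-bearing carbon, C5/C10 ring fusion, C8 ketone/methylidene carbon, C9 side-chain carbon, C11–C15 side chain; β = face of the C10 methyl). Names use naphthalene locants (1 = C4, 4a = C10, 5 = C9, 6 = C8, 8a = C5).
Remark 3: in step 3 the ligand antipode that delivers the (S)-acid is used.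

**Step 1**
Reactants: 1 6-methoxy-3,4-dihydronaphthalen-1(2H)-one
Product: 2 6-methoxy-3,4-dihydronaphthalen-1-yl trifluoromethanesulfonate
Conditions: LiHMDS, THF, −78 °C; PhNTf2, −78 → 0 °C
Reagents that add atoms: N-phenyl-bis(trifluoromethanesulfonimide) (O=S(=O)(N(c1ccccc1)S(=O)(=O)C(F)(F)F)C(F)(F)F)
Why: the aryl ketone has one enolisable side, so deprotonation and O-sulfonylation should give the single enol triflate (enol triflate formation).

**Step 2**
Reactants: 2 6-methoxy-3,4-dihydronaphthalen-1-yl trifluoromethanesulfonate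
Product: 3 6-methoxy-3,4-dihydronaphthalene-1-carboxylic acid
Conditions: Pd(OAc)2 (cat.), dppf (cat.), CO (1 atm), KOAc, DMF–H2O, 60 °C; then 1 M HCl
Reagents that add atoms: carbon monoxide ([C-]#[O+]); water (O)
Why: oxidative addition of the alkenyl triflate to Pd(0), CO insertion and capture of the acyl-palladium by acetate/water should give the conjugated acid (Pd-catalysed hydroxycarbonylation of enol triflates).

**Step 3**
Reactants: 3 6-methoxy-3,4-dihydronaphthalene-1-carboxylic acid
Product: 4 (S)-6-methoxy-1,2,3,4-tetrahydronaphthalene-1-carboxylic acid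
Conditions: [Ir(cod)(chiral spiro phosphine–oxazoline, SIPHOX type)]BArF (cat.), H2 (6 atm), Et3N (0.5 equiv), MeOH, rt
Reagents that add atoms: none
Why: carboxylate-directed Ir-catalysed asymmetric hydrogenation of α-aryl-α,β-unsaturated acids is well precedented, and the catalyst-controlled hydride delivery sets C4 as S, the stereocenter that relays chirality into the ring system.

**Step 4**
Reactants: 4 (S)-6-methoxy-1,2,3,4-tetrahydronaphthalene-1-carboxylic acid
Product: 7 (1S,8aR)-6-oxo-1,2,3,4,6,7,8,8a-octahydronaphthalene-1-carboxylic acid, via Birch dienol ether acid 5 (not isolated), via β,γ-unsaturated keto acid 6 (not isolated)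
Conditions: Li, NH3(l), THF, t-BuOH, −78 → −33 °C; NH4Cl; then 2 M HCl, THF, 40 °C
Reagents that add atoms: water (O)
Why: Birch reduction of the anisole ring (the carboxylate is inert and excess t-BuOH keeps the medium too weakly basic to deprotonate the α-CH) followed by enol ether hydrolysis and conjugation should give the Δ9(10)-8-octalone, with C5 set under equilibrating dienol conditions in favour of the epimer whose carboxyl is equatorial and trans to the C5–C6 bond (the minor epimer is separable and can be re-equilibrated).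

**Step 5**
Reactants: 7 (1S,8aR)-6-oxo-1,2,3,4,6,7,8,8a-octahydronaphthalene-1-carboxylic acid
Product: 8 2-(trimethylsilyl)ethyl (1S,8aR)-6-oxo-1,2,3,4,6,7,8,8a-octahydronaphthalene-1-carboxylate
Conditions: 2-(trimethylsilyl)ethanol, DCC, DMAP (cat.), CH2Cl2, 0 °C → rt
Reagents that add atoms: 2-(trimethylsilyl)ethanol (C[Si](C)(C)CCO)
Why: Steglich esterification installs an ester that should survive the organometallic and base steps and can be removed at the end by fluoride without touching a tertiary allylic acetate.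

**Step 6**
Reactants: 8 2-(trimethylsilyl)ethyl (1S,8aR)-6-oxo-1,2,3,4,6,7,8,8a-octahydronaphthalene-1-carboxylate
Product: 10 2-(trimethylsilyl)ethyl (1S,4aS,5R,8aR)-4a-methyl-6-oxo-5-[(4,4,5,5-tetramethyl-1,3,2-dioxaborolan-2-yl)methyl]decahydronaphthalene-1-carboxylate, via lithium enolate 9 (not isolated)
Conditions: Me2CuLi (from MeLi, CuI), Et2O, −40 → 0 °C; then ICH2Bpin, THF–HMPA, 0 °C → rt; then DBU (cat.), CH2Cl2, rt
Reagents that add atoms: lithium dimethylcuprate ([Li+].C[Cu-]C); 2-(iodomethyl)-4,4,5,5-tetramethyl-1,3,2-dioxaborolane (CC1(C)OB(CI)OC1(C)C)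
Why: the cuprate should add to C10 axially and anti to the C5–C4 bond, which gives the cis ring fusion (the classical cis-selective conjugate addition to Δ1(9)-octal-2-ones); the regiodefined C8–C9 enolate is C-alkylated by the α-iodo boronate, and the epimerisable C9 should settle equatorial and cis to the C10 methyl because the alternative is syn-axial to the C5–C4 bond.

**Step 7**
Reactants: 10 2-(trimethylsilyl)ethyl (1S,4aS,5R,8aR)-4a-methyl-6-oxo-5-[(4,4,5,5-tetramethyl-1,3,2-dioxaborolan-2-yl)methyl]decahydronaphthalene-1-carboxylate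
Product: 11 2-(trimethylsilyl)ethyl (1S,4aS,5S,8aR)-4a-methyl-6-methylidene-5-[(4,4,5,5-tetramethyl-1,3,2-dioxaborolan-2-yl)methyl]decahydronaphthalene-1-carboxylate
Conditions: Ph3PCH3Br, NaHMDS, THF, 0 → 60 °C
Reagents that add atoms: methyltriphenylphosphonium bromide (C[P+](c1ccccc1)(c1ccccc1)c1ccccc1.[Br-])
Why: Wittig methylenation of the hindered ketone; the basic ylide should not scramble stereochemistry because C9 is already in its preferred configuration and C4 is re-set in the next step.

**Step 8**
Reactants: 11 2-(trimethylsilyl)ethyl (1S,4aS,5S,8aR)-4a-methyl-6-methylidene-5-[(4,4,5,5-tetramethyl-1,3,2-dioxaborolan-2-yl)methyl]decahydronaphthalene-1-carboxylate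
Product: 13 2-(trimethylsilyl)ethyl (1S,4aR,5S,8aS)-1,4a-dimethyl-6-methylidene-5-[(4,4,5,5-tetramethyl-1,3,2-dioxaborolan-2-yl)methyl]decahydronaphthalene-1-carboxylate, via lithium ester enolate 12 (not isolated)
Conditions: LDA, THF, −78 → −30 °C; MeI, DMPU, −78 → 0 °C
Reagents that add atoms: iodomethane (CI)
Why: the exocyclic ester enolate should relieve A(1,3) strain by placing the C5–C6 bond axial, which puts the C10 methyl 1,3-diaxial over the β face, so MeI enters equatorially from the α face and the ester ends β, cis to the C10 methyl (enolate alkylation, the same sense that gives axial 19-esters in trans-fused 10-methyl decalins).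

**Step 9**
Reactants: 13 2-(trimethylsilyl)ethyl (1S,4aR,5S,8aS)-1,4a-dimethyl-6-methylidene-5-[(4,4,5,5-tetramethyl-1,3,2-dioxaborolan-2-yl)methyl]decahydronaphthalene-1-carboxylate
Product: 15 2-(trimethylsilyl)ethyl (1S,4aR,5S,8aS)-1,4a-dimethyl-6-methylidene-5-[2-(4,4,5,5-tetramethyl-1,3,2-dioxaborolan-2-yl)ethyl]decahydronaphthalene-1-carboxylate, via chloromethyl boronate complex 14 (not isolated)
Conditions: BrCH2Cl, n-BuLi, THF, −78 °C → rt
Reagents that add atoms: bromochloromethane (ClCBr)
Why: Matteson homologation: LiCH2Cl generated in the presence of the boronate adds to boron, and 1,2-migration of the primary alkyl group with loss of chloride inserts one CH2, moving boron from C11 to C12; the quaternary ester is too hindered to compete.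

**Step 10**
Reactants: 16 (S)-but-3-en-2-ol
Product: 17 (S)-but-3-en-2-yl N,N-diisopropylcarbamate
Conditions: iPr2NCOCl, Et3N, DMAP (cat.), CH2Cl2, 40 °C
Reagents that add atoms: N,N-diisopropylcarbamoyl chloride (CC(C)N(C(C)C)C(Cl)=O)
Why: O-carbamoylation does not touch the stereocenter and gives the carbamate that directs α-lithiation and later serves as the leaving group.

**Step 11**
Reactants: 17 (S)-but-3-en-2-yl N,N-diisopropylcarbamate; 15 2-(trimethylsilyl)ethyl (1S,4aR,5S,8aS)-1,4a-dimethyl-6-methylidene-5-[2-(4,4,5,5-tetramethyl-1,3,2-dioxaborolan-2-yl)ethyl]decahydronaphthalene-1-carboxylate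
Product: 21 2-(trimethylsilyl)ethyl (1S,4aR,5S,8aS)-5-[(3R)-3-hydroxy-3-methylpent-4-en-1-yl]-1,4a-dimethyl-6-methylidenedecahydronaphthalene-1-carboxylate, via lithiated carbamate 18 (not isolated), via boronate complex 19 (not isolated), via tertiary allylic boronic ester 20 (not isolated)
Conditions: 17, s-BuLi, TMEDA, Et2O, −78 °C; add 15, −78 °C → rt; then 2 M NaOH, 30% H2O2, THF, 0 °C
Reagents that add atoms: hydrogen peroxide (OO)
Why: s-BuLi/TMEDA removes the carbinol H of the carbamate with retention to give a chelated α-oxyallyllithium that holds its configuration at −78 °C; the boronic ester adds at the α-carbon with retention, and on warming the C12 methylene migrates from boron to C13 antiperiplanar to the departing carbamate (inversion at C13), after which oxidation replaces boron by OH with retention. The closest known reaction type is the lithiation–borylation of enantioenriched secondary allylic carbamates with primary alkyl pinacol boronates to give tertiary allylic boronic esters and alcohols. No ring is closed. The only new stereocenter, C13, is controlled by the configuration of (S)-but-3-en-2-ol: the net result is replacement of H by C12 with the C–O geometry kept, which corresponds to 13R. The step needs α- rather than γ-borylation, configurational integrity of the lithiated carbamate and no 1,3-boron shift in the tertiary allylic boronate; Li–O chelation with a boronic ester electrophile favours α-attack, low temperature and short lithiation time protect the configuration, and immediate oxidation traps the boronate. The neopentyl-type silylethyl ester and the 1,1-disubstituted alkene should be inert to the carbenoid.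

**Step 12**
Reactants: 21 2-(trimethylsilyl)ethyl (1S,4aR,5S,8aS)-5-[(3R)-3-hydroxy-3-methylpent-4-en-1-yl]-1,4a-dimethyl-6-methylidenedecahydronaphthalene-1-carboxylate
Product: 22 2-(trimethylsilyl)ethyl (1S,4aR,5S,8aS)-5-[(3R)-3-acetoxy-3-methylpent-4-en-1-yl]-1,4a-dimethyl-6-methylidenedecahydronaphthalene-1-carboxylate
Conditions: Ac2O, DMAP, Et3N, CH2Cl2, rt → 40 °C
Reagents that add atoms: acetic anhydride (CC(=O)OC(C)=O)
Why: DMAP-catalysed acylation of the tertiary allylic alcohol under basic conditions avoids ionisation of the allylic system and leaves C13 untouched.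

**Step 13**
Reactants: 22 2-(trimethylsilyl)ethyl (1S,4aR,5S,8aS)-5-[(3R)-3-acetoxy-3-methylpent-4-en-1-yl]-1,4a-dimethyl-6-methylidenedecahydronaphthalene-1-carboxylate
Product: 23 (1S,4aR,5S,8aS)-5-[(3R)-3-acetoxy-3-methylpent-4-en-1-yl]-1,4a-dimethyl-6-methylidenedecahydronaphthalene-1-carboxylic acid
Conditions: TBAF, THF, 0 °C → rt; then aq. NH4Cl
Reagents that add atoms: none
Why: fluoride attacks silicon and the silylethyl ester fragments to ethene, Me3SiF and the carboxylate, a cleavage that does not need attack at the hindered carbonyl and should leave the tertiary acetate and both alkenes intact.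

**Compound list**

1 | 6-methoxy-3,4-dihydronaphthalen-1(2H)-one | COc1ccc2c(c1)CCCC2=O | starting material
2 | 6-methoxy-3,4-dihydronaphthalen-1-yl trifluoromethanesulfonate | COc1ccc2c(c1)CCC=C2OS(=O)(=O)C(F)(F)F | intermediate
3 | 6-methoxy-3,4-dihydronaphthalene-1-carboxylic acid | COc1ccc2c(c1)CCC=C2C(=O)O | intermediate
4 | (S)-6-methoxy-1,2,3,4-tetrahydronaphthalene-1-carboxylic acid | COc1ccc2c(c1)CCC[C@@H]2C(=O)O | intermediate
5 | (S)-6-methoxy-1,2,3,4,5,8-hexahydronaphthalene-1-carboxylic acid (Birch dienol ether acid) | COC1=CCC2=C(C1)CCC[C@@H]2C(=O)O | intermediate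
6 | (S)-6-oxo-1,2,3,4,5,6,7,8-octahydronaphthalene-1-carboxylic acid (β,γ-unsaturated keto acid) | O=C1CCC2=C(C1)CCC[C@@H]2C(=O)O | intermediate
7 | (1S,8aR)-6-oxo-1,2,3,4,6,7,8,8a-octahydronaphthalene-1-carboxylic acid | O=C1CC[C@H]2C(=C1)CCC[C@@H]2C(=O)O | intermediate
8 | 2-(trimethylsilyl)ethyl (1S,8aR)-6-oxo-1,2,3,4,6,7,8,8a-octahydronaphthalene-1-carboxylate | O=C1CC[C@H]2C(=C1)CCC[C@@H]2C(=O)OCC[Si](C)(C)C | intermediate
9 | lithium enolate: 2-(trimethylsilyl)ethyl (1S,4aS,8aR)-6-(lithiooxy)-4a-methyl-1,2,3,4,4a,7,8,8a-octahydronaphthalene-1-carboxylate | C1=C(O[Li])CC[C@H]2[C@]1(C)CCC[C@@H]2C(=O)OCC[Si](C)(C)C | intermediate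
10 | 2-(trimethylsilyl)ethyl (1S,4aS,5R,8aR)-4a-methyl-6-oxo-5-[(4,4,5,5-tetramethyl-1,3,2-dioxaborolan-2-yl)methyl]decahydronaphthalene-1-carboxylate | CC1(C)OB(C[C@H]2C(=O)CC[C@H]3[C@]2(C)CCC[C@@H]3C(=O)OCC[Si](C)(C)C)OC1(C)C | intermediate
11 | 2-(trimethylsilyl)ethyl (1S,4aS,5S,8aR)-4a-methyl-6-methylidene-5-[(4,4,5,5-tetramethyl-1,3,2-dioxaborolan-2-yl)methyl]decahydronaphthalene-1-carboxylate | CC1(C)OB(C[C@H]2C(=C)CC[C@H]3[C@]2(C)CCC[C@@H]3C(=O)OCC[Si](C)(C)C)OC1(C)C | intermediate
12 | lithium ester enolate of 11 (C4=C19 ketene acetal; 5β-H, 9α-H, 10β-CH3) | CC1(C)OB(C[C@H]2C(=C)CC[C@H]3[C@]2(C)CCCC3=C(O[Li])OCC[Si](C)(C)C)OC1(C)C | intermediate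
13 | 2-(trimethylsilyl)ethyl (1S,4aR,5S,8aS)-1,4a-dimethyl-6-methylidene-5-[(4,4,5,5-tetramethyl-1,3,2-dioxaborolan-2-yl)methyl]decahydronaphthalene-1-carboxylate | CC1(C)OB(C[C@H]2C(=C)CC[C@H]3[C@]2(C)CCC[C@]3(C)C(=O)OCC[Si](C)(C)C)OC1(C)C | intermediate
14 | lithium (chloromethyl)boronate complex of 13 | [Li+].ClC[B-]1(C[C@H]2C(=C)CC[C@H]3[C@]2(C)CCC[C@]3(C)C(=O)OCC[Si](C)(C)C)OC(C)(C)C(C)(C)O1 | intermediate
15 | 2-(trimethylsilyl)ethyl (1S,4aR,5S,8aS)-1,4a-dimethyl-6-methylidene-5-[2-(4,4,5,5-tetramethyl-1,3,2-dioxaborolan-2-yl)ethyl]decahydronaphthalene-1-carboxylate | CC1(C)OB(CC[C@H]2C(=C)CC[C@H]3[C@]2(C)CCC[C@]3(C)C(=O)OCC[Si](C)(C)C)OC1(C)C | intermediate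
16 | (S)-but-3-en-2-ol | C=C[C@H](C)O | starting material
17 | (S)-but-3-en-2-yl N,N-diisopropylcarbamate | C=C[C@H](C)OC(=O)N(C(C)C)C(C)C | intermediate
18 | (S)-2-lithiobut-3-en-2-yl N,N-diisopropylcarbamate (Li in place of H, retention) | C=C[C@]([Li])(C)OC(=O)N(C(C)C)C(C)C | intermediate
19 | lithium boronate complex of 15 with 18 (B in place of Li, retention) | [Li+].C=C[C@]([B-]1(CC[C@H]2C(=C)CC[C@H]3[C@]2(C)CCC[C@]3(C)C(=O)OCC[Si](C)(C)C)OC(C)(C)C(C)(C)O1)(C)OC(=O)N(C(C)C)C(C)C | intermediate
20 | 2-(trimethylsilyl)ethyl (1S,4aR,5S,8aS)-1,4a-dimethyl-6-methylidene-5-[(3S)-3-methyl-3-(4,4,5,5-tetramethyl-1,3,2-dioxaborolan-2-yl)pent-4-en-1-yl]decahydronaphthalene-1-carboxylate | C=C[C@@](C)(CC[C@H]1C(=C)CC[C@H]2[C@]1(C)CCC[C@]2(C)C(=O)OCC[Si](C)(C)C)B1OC(C)(C)C(C)(C)O1 | intermediate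
21 | 2-(trimethylsilyl)ethyl (1S,4aR,5S,8aS)-5-[(3R)-3-hydroxy-3-methylpent-4-en-1-yl]-1,4a-dimethyl-6-methylidenedecahydronaphthalene-1-carboxylate | C=C[C@@](C)(CC[C@H]1C(=C)CC[C@H]2[C@]1(C)CCC[C@]2(C)C(=O)OCC[Si](C)(C)C)O | intermediate
22 | 2-(trimethylsilyl)ethyl (1S,4aR,5S,8aS)-5-[(3R)-3-acetoxy-3-methylpent-4-en-1-yl]-1,4a-dimethyl-6-methylidenedecahydronaphthalene-1-carboxylate | C=C[C@@](C)(CC[C@H]1C(=C)CC[C@H]2[C@]1(C)CCC[C@]2(C)C(=O)OCC[Si](C)(C)C)OC(C)=O | intermediate
23 | (1S,4aR,5S,8aS)-5-[(3R)-3-acetoxy-3-methylpent-4-en-1-yl]-1,4a-dimethyl-6-methylidenedecahydronaphthalene-1-carboxylic acid, i.e. (13R)-13-acetoxy-5β-labda-8(17),14-dien-19-oic acid | C=C[C@@](C)(CC[C@H]1C(=C)CC[C@H]2[C@]1(C)CCC[C@]2(C)C(=O)O)OC(C)=O | target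

**Count**

Total steps: 13. Longest linear sequence: 12 (steps 1–9 and 11–13; step 10 is the side branch).

**Three steps most likely to fail**

Step 11. What may go wrong: loss of configuration of the lithiated allyl carbamate before borylation, competing γ-borylation of the allyl anion, or 1,3-boron shift of the tertiary allylic boronate before oxidation. The fallback sets out from 15 and returns at 21. The same C12–C13 bond is made as a C(sp3)–C(sp2) bond by B-alkyl Suzuki–Miyaura coupling of 15 with (E)-3-iodobut-2-en-1-ol (Pd(dppf)Cl2, Ag2O, K2CO3, THF, 70 °C), which should give the E-allylic alcohol F1. Sharpless asymmetric epoxidation (Ti(OiPr)4, D-(−)-DIPT, t-BuOOH, CH2Cl2, −20 °C) should touch only the allylic-alcohol alkene and give the (2R,3R)-epoxy alcohol F2, which sets C13 by reagent control. Iodination (I2, PPh3, imidazole) gives the epoxy iodide F3, and zinc dust in EtOH/AcOH opens it by reductive elimination to the tertiary allylic alcohol 21 with the C13–O bond untouched.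

Step 8. What may go wrong: poor facial selectivity in the enolate methylation (attack on the β face through the other ring conformer), which would give the C4 epimer.

Step 6. What may go wrong: O-alkylation or sluggish C-alkylation of the hindered cuprate-derived enolate by the α-iodo boronate. The fallback sets out from 8 and returns at 10. After the same cuprate addition the enolate is trapped with dimethylmethyleneiminium iodide (Eschenmoser's salt) to give the Mannich base F4. Quaternisation with MeI and elimination with DBU give the α-methylene ketone F5. Copper-catalysed conjugate borylation (B2pin2, CuCl, NaOtBu, DPEphos, MeOH, THF) followed by DBU equilibration at C9 should give 10.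

**Further compounds**

F1 | step 11 | 2-(trimethylsilyl)ethyl (1S,4aR,5S,8aS)-5-[(E)-5-hydroxy-3-methylpent-3-en-1-yl]-1,4a-dimethyl-6-methylidenedecahydronaphthalene-1-carboxylate | OC/C=C(\C)CC[C@H]1C(=C)CC[C@H]2[C@]1(C)CCC[C@]2(C)C(=O)OCC[Si](C)(C)C
F2 | step 11 | 2-(trimethylsilyl)ethyl (1S,4aR,5S,8aS)-5-{2-[(2R,3R)-3-(hydroxymethyl)-2-methyloxiran-2-yl]ethyl}-1,4a-dimethyl-6-methylidenedecahydronaphthalene-1-carboxylate | OC[C@H]1O[C@]1(C)CC[C@H]2C(=C)CC[C@H]3[C@]2(C)CCC[C@]3(C)C(=O)OCC[Si](C)(C)C
F3 | step 11 | 2-(trimethylsilyl)ethyl (1S,4aR,5S,8aS)-5-{2-[(2R,3S)-3-(iodomethyl)-2-methyloxiran-2-yl]ethyl}-1,4a-dimethyl-6-methylidenedecahydronaphthalene-1-carboxylate | IC[C@H]1O[C@]1(C)CC[C@H]2C(=C)CC[C@H]3[C@]2(C)CCC[C@]3(C)C(=O)OCC[Si](C)(C)C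
F4 | step 6 | 2-(trimethylsilyl)ethyl (1S,4aS,5S,8aR)-5-[(dimethylamino)methyl]-4a-methyl-6-oxodecahydronaphthalene-1-carboxylate | CN(C)C[C@H]1C(=O)CC[C@H]2[C@]1(C)CCC[C@@H]2C(=O)OCC[Si](C)(C)C
F5 | step 6 | 2-(trimethylsilyl)ethyl (1S,4aS,8aR)-4a-methyl-5-methylidene-6-oxodecahydronaphthalene-1-carboxylate | C=C1C(=O)CC[C@H]2[C@]1(C)CCC[C@@H]2C(=O)OCC[Si](C)(C)C
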